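**Strategy.** Ring C is disconnected at three bonds around C4 and C2: C4a–C4, C4–C3 and O1–C2. The carbonyl carbon C4 is a single carbon between C4a of ring A and C3, and ring A is symmetric about the C4a/C7 axis, so the oxygens that become O1 and the 5-OH are equivalent. One palladium-catalysed operation therefore joins a symmetric 2-iodoresorcinol, carbon monoxide and phenylacetylene into the flavone with no regiochemical choice. The precursor carries both arms as 2-(benzyloxy)benzyl groups, installed already protected, so no phenol needs to be differentiated and the last step is a neutral hydrogenolysis. C2 is set afterwards by copper hydride conjugate reduction.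

Key step: step 4

Assumption: (S)-DTBM-SEGPHOS is taken to send hydride to the face of C2 that gives the 2S product; if the first run shows the opposite sense, (R)-DTBM-SEGPHOS is used and nothing else changes.

**Step 1**
Reactants: 1 methyl 2,6-dihydroxy-4-methoxybenzoate; 2 [2-(benzyloxy)phenyl]methanol (2.3 equiv)
Product: 4 methyl 3,5-bis[2-(benzyloxy)benzyl]-2,6-dihydroxy-4-methoxybenzoate, via mono-benzylated benzoate 3 (not isolated)
Conditions: Sc(OTf)3 (10 mol%), MeNO2, 50 °C, slow addition of 2
Reagents that add atoms: none
Why: Friedel–Crafts benzylation with a benzylic alcohol under Lewis acid catalysis: the benzyl cation from 2, stabilised by its ortho-benzyloxy group, should attack C3 and then C5 of ring A, the only open positions, each flanked by OH and OMe and para to the second OH, while the ester keeps C1 closed and the arm oxygens arrive already protected.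

**Step 2**
Reactants: 4 methyl 3,5-bis[2-(benzyloxy)benzyl]-2,6-dihydroxy-4-methoxybenzoate
Product: 6 4,6-bis[2-(benzyloxy)benzyl]-5-methoxybenzene-1,3-diol, via benzoic acid 5 (not isolated)
Conditions: KOH, EtOH/H2O, reflux, Ar; then aq. HCl to pH 3, 50 °C
Reagents that add atoms: none
Why: Ester saponification followed by decarboxylation of a 2,6-dihydroxybenzoic acid, which should lose CO2 readily through ipso protonation of its phloroglucinol-type ring (a vinylogous β-keto acid), under conditions to which benzyl and methyl ethers are inert.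

**Step 3**
Reactants: 6 4,6-bis[2-(benzyloxy)benzyl]-5-methoxybenzene-1,3-diol
Product: 7 4,6-bis[2-(benzyloxy)benzyl]-2-iodo-5-methoxybenzene-1,3-diol
Conditions: I2 (1.05 equiv), NaHCO3, THF/H2O, 0 °C, dark
Reagents that add atoms: iodine (I2), SMILES II
Why: Electrophilic aromatic iodination of a resorcinol with buffered iodine: C2 is the only unsubstituted carbon of ring A and is activated by two ortho hydroxyls and the para methoxy group, whereas the alkoxy-substituted arm rings should not react with iodine under these conditions.

**Step 4**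
Reactants: 7 4,6-bis[2-(benzyloxy)benzyl]-2-iodo-5-methoxybenzene-1,3-diol; 8 phenylacetylene; 9 carbon monoxide
Product: 12 6,8-bis[2-(benzyloxy)benzyl]-5-hydroxy-7-methoxyflavone, via aryl ynone 10 (not isolated), via enaminone 11 (not isolated)
Conditions: PdCl2(PPh3)2 (5 mol%), Et2NH, CO (10 bar), 90 °C
Reagents that add atoms: none
Why: Oxidative addition of the C–I bond of 7 to zerovalent palladium (generated from PdCl2(PPh3)2 in the flask) is followed by migratory insertion of 9, and the resulting aroyl complex of divalent palladium is alkynylated by 8 and reductively eliminates aryl ynone 10, which creates C4a–C4 and C4–C3. Conjugate addition of diethylamine to 10 gives enaminone 11; one of the two flanking phenol oxygens then attacks the amine-bearing carbon and expels diethylamine (6-endo-trig addition–elimination), which forms O1–C2 and closes ring C, the only ring made here. The closest known reaction type is the palladium-catalysed carbonylative coupling of ortho-iodophenols with terminal alkynes to flavones. No stereocentre is created, so the flat flavone carries nothing that could be lost before C2 is set in step 5. The step needs carbonylative coupling to win over direct alkynylation, which CO pressure and the absence of a copper cocatalyst should secure, and six-membered closure to win over five-membered aurone closure, which the amine adduct 11 should secure by making the phenyl-bearing carbon the electrophilic site. A choice between the two phenols does not arise, because 7 has a mirror plane through its C–I and C–OMe carbons; the phenol that is not used becomes the chelated 5-OH.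

**Step 5**
Reactants: 12 6,8-bis[2-(benzyloxy)benzyl]-5-hydroxy-7-methoxyflavone
Product: 15 (2S)-6,8-bis[2-(benzyloxy)benzyl]-5-hydroxy-7-methoxyflavanone, via silyl ether 13 (not isolated), via silyl enol ether 14 (not isolated)
Conditions: Cu(OAc)2·H2O (5 mol%), (S)-DTBM-SEGPHOS (5.5 mol%), (EtO)2MeSiH (4 equiv), toluene, 0 °C to rt; then 1 M HCl, THF, 0 °C
Reagents that add atoms: none
Why: Copper hydride asymmetric conjugate reduction (1,4-hydrosilylation) of the chromone enone: the bisphosphine-bound copper hydride should first cap the 5-OH by dehydrogenative silylation (13), then deliver hydride to C2 on the face chosen by the chiral ligand, which sets the 2S centre, and the copper enolate is trapped by the silane as neutral silyl enol ether 14, so that no free enolate or base that could open ring C is present before mild acid releases 15.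

**Step 6**
Reactants: 15 (2S)-6,8-bis[2-(benzyloxy)benzyl]-5-hydroxy-7-methoxyflavanone
Product: 16 7-methoxydichamanetin, (2S)-5-hydroxy-6,8-bis(2-hydroxybenzyl)-7-methoxy-2-phenyl-2,3-dihydro-4H-chromen-4-one
Conditions: H2 (1 atm), 10% Pd/C, EtOAc, rt
Reagents that add atoms: none
Why: Catalytic hydrogenolysis of the two aryl benzyl ethers under neutral conditions, which should cleave far faster than the cyclic benzylic C2–O1 bond or the chelated C4 ketone and exposes the C2 centre to neither acid nor base.

**Compound list**

1 | methyl 2,6-dihydroxy-4-methoxybenzoate | COC(=O)c1c(O)cc(OC)cc1O | starting material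
2 | [2-(benzyloxy)phenyl]methanol (2-benzyloxybenzyl alcohol) | OCc1ccccc1OCc1ccccc1 | starting material
3 | methyl 3-[2-(benzyloxy)benzyl]-2,6-dihydroxy-4-methoxybenzoate (mono-benzylated benzoate, formed in the flask) | COC(=O)c1c(O)cc(OC)c(Cc2ccccc2OCc2ccccc2)c1O | intermediate
4 | methyl 3,5-bis[2-(benzyloxy)benzyl]-2,6-dihydroxy-4-methoxybenzoate | COC(=O)c1c(O)c(Cc2ccccc2OCc2ccccc2)c(OC)c(Cc2ccccc2OCc2ccccc2)c1O | intermediate
5 | 3,5-bis[2-(benzyloxy)benzyl]-2,6-dihydroxy-4-methoxybenzoic acid (formed in the flask) | OC(=O)c1c(O)c(Cc2ccccc2OCc2ccccc2)c(OC)c(Cc2ccccc2OCc2ccccc2)c1O | intermediate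
6 | 4,6-bis[2-(benzyloxy)benzyl]-5-methoxybenzene-1,3-diol | COc1c(Cc2ccccc2OCc2ccccc2)c(O)cc(O)c1Cc1ccccc1OCc1ccccc1 | intermediate
7 | 4,6-bis[2-(benzyloxy)benzyl]-2-iodo-5-methoxybenzene-1,3-diol | COc1c(Cc2ccccc2OCc2ccccc2)c(O)c(I)c(O)c1Cc1ccccc1OCc1ccccc1 | intermediate
8 | phenylacetylene | C#Cc1ccccc1 | starting material
9 | carbon monoxide | [C-]#[O+] | starting material
10 | 1-{3,5-bis[2-(benzyloxy)benzyl]-2,6-dihydroxy-4-methoxyphenyl}-3-phenylprop-2-yn-1-one (aryl ynone, formed in the flask) | COc1c(Cc2ccccc2OCc2ccccc2)c(O)c(C(=O)C#Cc2ccccc2)c(O)c1Cc1ccccc1OCc1ccccc1 | intermediate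
11 | (E)-1-{3,5-bis[2-(benzyloxy)benzyl]-2,6-dihydroxy-4-methoxyphenyl}-3-(diethylamino)-3-phenylprop-2-en-1-one (enaminone, formed in the flask) | COc1c(Cc2ccccc2OCc2ccccc2)c(O)c(C(=O)/C=C(/N(CC)CC)c2ccccc2)c(O)c1Cc1ccccc1OCc1ccccc1 | intermediate
12 | 6,8-bis[2-(benzyloxy)benzyl]-5-hydroxy-7-methoxy-2-phenyl-4H-chromen-4-one (the flavone) | COc1c(Cc2ccccc2OCc2ccccc2)c(O)c2c(c1Cc1ccccc1OCc1ccccc1)OC(c1ccccc1)=CC2=O | intermediate
13 | 6,8-bis[2-(benzyloxy)benzyl]-5-{[diethoxy(methyl)silyl]oxy}-7-methoxy-2-phenyl-4H-chromen-4-one (silyl ether, formed in the flask) | COc1c(Cc2ccccc2OCc2ccccc2)c(O[Si](C)(OCC)OCC)c2c(c1Cc1ccccc1OCc1ccccc1)OC(c1ccccc1)=CC2=O | intermediate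
14 | (2S)-6,8-bis[2-(benzyloxy)benzyl]-4,5-bis{[diethoxy(methyl)silyl]oxy}-7-methoxy-2-phenyl-2H-chromene (silyl enol ether, formed in the flask) | COc1c(Cc2ccccc2OCc2ccccc2)c(O[Si](C)(OCC)OCC)c2c(c1Cc1ccccc1OCc1ccccc1)O[C@H](c1ccccc1)C=C2O[Si](C)(OCC)OCC | intermediate
15 | (2S)-6,8-bis[2-(benzyloxy)benzyl]-5-hydroxy-7-methoxy-2-phenyl-2,3-dihydro-4H-chromen-4-one (the protected flavanone) | COc1c(Cc2ccccc2OCc2ccccc2)c(O)c2c(c1Cc1ccccc1OCc1ccccc1)O[C@H](c1ccccc1)CC2=O | intermediate
16 | 7-methoxydichamanetin, (2S)-5-hydroxy-6,8-bis(2-hydroxybenzyl)-7-methoxy-2-phenyl-2,3-dihydro-4H-chromen-4-one | COc1c(Cc2ccccc2O)c(O)c2c(c1Cc1ccccc1O)O[C@H](c1ccccc1)CC2=O | target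

Total step count: 6. Longest linear sequence: 6 steps (1 to 16).

**Steps most likely to fail**

Step 4. The electron-rich, doubly ortho-substituted aryl–palladium species may lose iodine by reduction before CO is taken up. It may also couple directly with the alkyne and close to a benzofuran, or the aroyl–palladium species may be captured by diethylamine. The fallback sets out from resorcinol 6 and comes back at flavone 12 by classical chemistry. Friedel–Crafts C-acetylation of the one open ring carbon (Ac2O, BF3·OEt2, 0 °C to room temperature) should give 1-{3,5-bis[2-(benzyloxy)benzyl]-2,6-dihydroxy-4-methoxyphenyl}ethan-1-one F1. Claisen–Schmidt condensation with benzaldehyde (KOH, EtOH) should give the chalcone (E)-1-{3,5-bis[2-(benzyloxy)benzyl]-2,6-dihydroxy-4-methoxyphenyl}-3-phenylprop-2-en-1-one F2. Oxidative cyclisation with catalytic I2 in DMSO at 120 °C should then close ring C to 12.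

Step 5. Facial discrimination may be insufficient on a flavone that carries a bulky arm at C8 next to O1. The chelating 5-OH/C4=O pair may slow turnover, and configuration could erode if ring C opens at the enolate stage. The fallback sets out from flavone 12 and comes back at 15 by resolution instead of asymmetric alkene reduction. Non-selective 1,4-reduction with L-Selectride (THF, −78 °C, acetic acid quench) should give racemic 6,8-bis[2-(benzyloxy)benzyl]-5-hydroxy-7-methoxyflavanone F3. Kinetic resolution by asymmetric transfer hydrogenation follows, with RuCl(p-cymene)(TsDPEN) in the antipode that consumes the 2R ketone and HCO2H/Et3N. It should reduce the unwanted enantiomer to the cis-alcohol (2R,4R)-6,8-bis[2-(benzyloxy)benzyl]-7-methoxy-2-phenylchromane-4,5-diol F4 and leave 15, which is separated by chromatography.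

Step 1. Ionisation of 2 may be followed by loss of the O-benzyl group, either by internal hydride shift from the OCH2Ph carbon to the cationic carbon or by acid-induced debenzylation. Self-condensation of 2 may also outrun attack on ring A. The fallback sets out from benzoate 1 and comes back at 4 through an ortho-quinone methide instead of a benzyl cation. Heating 1 with 2-hydroxybenzyl alcohol and ZnCl2 in 1,4-dioxane should give methyl 2,6-dihydroxy-3,5-bis(2-hydroxybenzyl)-4-methoxybenzoate F5. Its two arm phenols are then benzylated selectively (BnBr 2.1 equiv, K2CO3, acetone, room temperature). The ring A hydroxyls are hydrogen-bonded to the ester and flanked on both sides, so they should react last.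

**Further compounds**

F1 | step 4 | 1-{3,5-bis[2-(benzyloxy)benzyl]-2,6-dihydroxy-4-methoxyphenyl}ethan-1-one | COc1c(Cc2ccccc2OCc2ccccc2)c(O)c(C(C)=O)c(O)c1Cc1ccccc1OCc1ccccc1
F2 | step 4 | (E)-1-{3,5-bis[2-(benzyloxy)benzyl]-2,6-dihydroxy-4-methoxyphenyl}-3-phenylprop-2-en-1-one | COc1c(Cc2ccccc2OCc2ccccc2)c(O)c(C(=O)/C=C/c2ccccc2)c(O)c1Cc1ccccc1OCc1ccccc1
F3 | step 5 | racemic 6,8-bis[2-(benzyloxy)benzyl]-5-hydroxy-7-methoxy-2-phenyl-2,3-dihydro-4H-chromen-4-one | COc1c(Cc2ccccc2OCc2ccccc2)c(O)c2c(c1Cc1ccccc1OCc1ccccc1)OC(c1ccccc1)CC2=O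
F4 | step 5 | (2R,4R)-6,8-bis[2-(benzyloxy)benzyl]-7-methoxy-2-phenyl-3,4-dihydro-2H-chromene-4,5-diol | COc1c(Cc2ccccc2OCc2ccccc2)c(O)c2c(c1Cc1ccccc1OCc1ccccc1)O[C@@H](c1ccccc1)C[C@H]2O
F5 | step 1 | methyl 2,6-dihydroxy-3,5-bis(2-hydroxybenzyl)-4-methoxybenzoate | COC(=O)c1c(O)c(Cc2ccccc2O)c(OC)c(Cc2ccccc2O)c1O
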